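## Structural features

The target is a (2S)-flavanone: a chroman-4-one (ring C, O1–C2–C3–C4) fused along C4a–C8a to benzene ring A, with an unsubstituted phenyl ring B on C2. C2 is the only stereocentre; it is benzylic, carries the ring oxygen and lies beta to the C4 carbonyl, so a base that enolises C3 can expel the phenoxide, open ring C to an achiral chalcone and return racemic material. Ring A is a phloroglucinol core whose three oxygens are all different: a free 5-OH hydrogen-bonded to the C4 carbonyl, a prenyl ether at C7 and the ring oxygen at C8a. Its other positions carry a C-prenyl group (C8), the acyl carbon (C4a) and one hydrogen (C6). Both prenyl groups are trisubstituted alkenes that rule out hydrogenation, strong protic or Lewis acids (the C8 chain would cyclise onto a neighbouring oxygen) and electrophilic halogen. The real difficulty is regiochemical: C-prenyl must go to C8 and not C6, and the three oxygens must be told apart, without putting the finished flavanone under basic conditions. The key step uses the fact that C5 (oxygen), C6 (H), C7 (oxygen) and C8 (carbon substituent) follow one another exactly as the carbonyl carbon of a ketene, the two carbons of an ynol ether and the alpha carbon of the ketene do, while C8a=C4a with its oxygen is the enol-ether double bond of a 2,3-dihydro-4H-pyran-4-one that already holds ring C and C2.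

## Logic of the disconnections

28 to 25 + 26. The ether bond between O7 and the allylic CH2 is cut. O7 is the only ring A oxygen that leaves the ring-forming step as a silyl ether, so it can be unmasked and alkylated in one operation while the chelated 5-OH stays free. The gain is that the heat- and acid-sensitive allyl aryl ether is absent from all earlier steps. The forward step must free the 7-phenoxide without enolising C3 and must alkylate on oxygen, not on C6.

25 to 16 + 20. Three bonds of ring A are cut: C5–C6, C7–C8 and C4a–C5. This removes the whole hexasubstituted benzene ring and leaves 16, which carries ring C, C2 and the future C8 prenyl group, plus the two-carbon unit 20, which brings C6 and C7 with its oxygen. The forward step must convert 16 into 21 faster than the carbene finds other exits, must join 21 and 20 in one orientation only, and must run on to the phenol without acid or base.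

20 to 17. The C(sp)–O bond and the O–Si bond are cut, leading back to 17 through 18 and 19. The parent compound 20 is not taken to be a stock item, and the oxygen is best placed on a preformed acetylide. Oxygen transfer must outrun disproportionation of 18, and 19 must be silylated on oxygen.

16 to 13. The C=N2 unit is removed from the methylene next to the side-chain carbonyl, the carbon that becomes C8. This reduces the photochemical precursor to a plain ketone. The forward step must activate that methylene and not C3 of the ring, and the base must not open the ring at C2.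

13 to 12 to 10. First the side-chain carbonyl is taken back to the alcohol level (12), because an alkyne flanked by two carbonyls would have no single sense of polarisation in the ring closure. Then the O1–C6 bond of the pyranone (O1–C8a of the target) is cut, opening ring C to the acyclic ynone 10. Ring C and its stereocentre then come from an open-chain carbinol whose C–O bond is never broken. The cyclisation must be 6-endo and not 5-exo, and the silyl ether must come off without base.

10 to 3 + 7. The bond between the carbonyl carbon (C4 of the target) and the alkyne carbon (C4a) is cut. This is the convergent step, dividing the skeleton into a three-carbon chiral piece and an eight-carbon side-chain piece. It needs an acyl donor that stops at the ketone and a nucleophile (8) that tolerates the alkoxide 9.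

3 to 1, and 7 to 6 to 4 + 5. The amide C–N bond of 3 is cut back to 1, which supplies C2 with its oxygen and phenyl group in place. In 7 the O–Si bond and then the bond between the carbinol carbon and the alkyne are cut, giving 4 and 5. The demands are small: amide formation without protecting the hydroxyl, and a carbinol centre in 6 that may be racemic because it is oxidised later.

## Other disconnections considered

Alternative 1: The cut runs through ring C at O1–C2 and C3–C4 and leaves ring A intact. A chiral phosphoric acid would ionise benzylic alcohol A1 to the ortho-quinone methide A2, which would add styrene A3 across its carbonyl oxygen and exocyclic methylene to give flavan A4, with C2 set by the catalyst.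
- In favour: both partners are simple and achiral, and two bonds and the stereocentre arise in one catalytic step. No diazo compound, azide or light is needed, so on operational safety this alternative is the better one.
- Against: A3 has no hydrogen-bonding group by which the chiral acid could hold it, so face selection is the weak point. A4 is at the flavan oxidation level, and C4 must be oxidised beside an equally activated C2–H. The two benzyl ethers do not distinguish O5 from O7 and can only be removed by hydrogenolysis, before any prenyl group is present. The C8 prenyl group would come afterwards by a 5-O-prenyl shift that can also end at C6.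
- Comparison: on structure the chosen plan is stronger, since it fixes all six positions of ring A in the ring-forming step. On mechanism the two are equal in mildness; the alternative is better precedented as a reaction class but weaker in enantiocontrol, whereas the chosen plan takes C2 from the chiral pool. On step economy the alternative reaches the bicyclic core sooner but needs about six operations after its key step against one.

Alternative 2: The cut is the aryl ether bond O1–C8a. Bromo alcohol A5, with the (S)-carbinol in place and C4 held as a silyl ether, would close to flavan A6 under CuI, a phenanthroline ligand and Cs2CO3.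
- In favour: intramolecular CuI-catalysed C–O coupling of secondary alcohols is well established, so this key step is better precedented than the chosen one. The C–O bond at the stereocentre is not broken, which is equal to the chosen plan. With C4 at the alcohol level there is no beta-elimination path during the coupling.
- Against: A5 needs its own asymmetric entry and several protecting-group steps. The bromide sits on an electron-rich ring next to a bulky carbon, which calls for about 110 °C in the presence of two allyl aryl ethers. Desilylation, oxidation at C4 and an Eu(fod)3-catalysed shift of the 5-O-prenyl group to C8 would still follow, and that shift must choose C8 over C6 and leave the 7-O-prenyl ether alone.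
- Comparison: on structure the alternative builds on a symmetrical bis-ether and reaches the 5-OH/8-prenyl pattern only at the end, while the chosen plan installs it directly. On mechanism the alternative is the safer in precedent and the chosen plan the gentler towards C2 once the ketone exists. On step economy the alternative is longer by roughly three to four steps.

Alternative 3: Two bonds are cut, C4–C4a and O1–C8a. Aryllithium A8 would attack the carbonyl of beta-lactone A7 (available from 1), the ring would open to the lithium alkoxide of a beta-hydroxy aryl ketone, and on warming the alkoxide would displace the ortho fluoride to give flavanone A9.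
- In favour: it is the shortest plan, forming ring C and the acyl link in one flask from the same chiral pool. On step economy it is better than the chosen plan.
- Against: an ortho-fluoroaryllithium loses LiF to an aryne unless kept very cold. The lactone can also open at the benzylic carbon or take a second aryllithium. The fluoroarene carries two donor oxygens, so substitution is slow and the alkoxide has time for retro-aldol cleavage or dehydration to a chalcone, whose re-closure would be racemic. A9 still needs the same late 5-O to C8 prenyl migration as Alternative 2.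
- Comparison: on structure A9 is symmetrical in its oxygens and the final pattern rests on one regioselective rearrangement, against direct placement in the chosen plan. On mechanism the alternative uses strongly basic anionic conditions where the beta-oxygenated ketone is most fragile, so the chosen plan is better for C2. On step economy the alternative is better by about four steps if every step held.

Key step: step 9

Remark on the chemistry: compounds 6 to 12 are carried as mixtures at the side-chain carbinol carbon, which step 6 turns into a carbonyl; 20 is taken to be a non-catalogue compound and is made in step 8.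

## Steps

Step 1
Reactants: 1 (S)-3-hydroxy-3-phenylpropanoic acid
Product: 3 (S)-3-hydroxy-N-methoxy-N-methyl-3-phenylpropanamide, via benzotriazolyl ester 2 (not isolated)
Conditions: EDC·HCl, HOBt, CH2Cl2, 0 °C; then MeNH(OMe)·HCl, N-methylmorpholine, 0 °C to rt
Reagents that add atoms: N,O-dimethylhydroxylamine hydrochloride, CNOC.Cl; 1-hydroxybenzotriazole, On1nnc2ccccc12 (in 2 only)
Why: Carbodiimide amide coupling through the active ester; the secondary benzylic hydroxyl is far less nucleophilic than the amine and needs no protection, and the carbinol centre is not involved.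

Step 2
Reactants: 4 5-methylhex-4-enal; 5 ethynylmagnesium bromide
Product: 6 (±)-7-methyloct-6-en-1-yn-3-ol
Conditions: THF, 0 °C to rt; aq. NH4Cl
Reagents that add atoms: none
Why: 1,2-Addition of an alkynyl Grignard reagent to an aldehyde; the new carbinol centre is left racemic on purpose because step 6 oxidises it.

Step 3
Reactants: 6 (±)-7-methyloct-6-en-1-yn-3-ol
Product: 7 (±)-triethyl[(7-methyloct-6-en-1-yn-3-yl)oxy]silane
Conditions: TESCl, imidazole, DMAP (cat.), CH2Cl2, 0 °C to rt
Reagents that add atoms: chlorotriethylsilane, CC[Si](Cl)(CC)CC
Why: Standard silylation of a secondary alcohol; the triethylsilyl ether survives n-BuLi, keeps the propargylic oxygen from disturbing the ynone, and is cleaved by mild acid in the flask of step 5.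

Step 4
Reactants: 7 (±)-triethyl[(7-methyloct-6-en-1-yn-3-yl)oxy]silane; 3 (S)-3-hydroxy-N-methoxy-N-methyl-3-phenylpropanamide
Product: 10 (1S)-1-hydroxy-10-methyl-1-phenyl-6-(triethylsilyloxy)undec-9-en-4-yn-3-one (both C6 epimers), via lithium alkynide 8 (not isolated), via lithium alkoxide 9 (not isolated)
Conditions: 7 (1.3 equiv), n-BuLi, THF, −78 °C; separately 3, LiN(SiMe3)2 (1.0 equiv), THF, −78 °C; alkynide added to alkoxide, −78 to −20 °C; aq. NH4Cl at −20 °C
Reagents that add atoms: none
Why: Weinreb ketone synthesis with a lithium acetylide; the chelated tetrahedral adduct stops at the ketone stage, the preformed alkoxide 9 saves alkynide, and the cold buffered quench keeps the beta-hydroxy ynone from dehydration or retro-aldol cleavage.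

Step 5
Reactants: 10 (1S)-1-hydroxy-10-methyl-1-phenyl-6-(triethylsilyloxy)undec-9-en-4-yn-3-one
Product: 12 (2S)-6-(1-hydroxy-5-methylhex-4-en-1-yl)-2-phenyl-2,3-dihydro-4H-pyran-4-one (both carbinol epimers), via silyl ether 11 (not isolated)
Conditions: AgOTf (5 mol %), CH2Cl2, rt, dark; then MeOH, PPTS (cat.), rt
Reagents that add atoms: none
Why: 6-endo-dig oxa-Michael cyclisation of a beta-hydroxy ynone, in which the alkyne activated by AgOTf is attacked at the carbon beta to the carbonyl to give the vinylogous ester and not the five-membered ring; the carbinol oxygen becomes O1, so C2 keeps its (S) configuration, and acidic methanolysis then removes the triethylsilyl group without base.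

Step 6
Reactants: 12 (2S)-6-(1-hydroxy-5-methylhex-4-en-1-yl)-2-phenyl-2,3-dihydro-4H-pyran-4-one
Product: 13 (S)-6-(5-methylhex-4-enoyl)-2-phenyl-2,3-dihydro-4H-pyran-4-one
Conditions: Dess–Martin periodinane, CH2Cl2, 0 °C to rt
Reagents that add atoms: none
Why: Dess–Martin oxidation of a secondary allylic alcohol under near-neutral conditions; both carbinol epimers converge on one ketone and neither the trisubstituted alkene nor C2 is touched.

Step 7
Reactants: 13 (S)-6-(5-methylhex-4-enoyl)-2-phenyl-2,3-dihydro-4H-pyran-4-one
Product: 16 (S)-6-(2-diazo-5-methylhex-4-enoyl)-2-phenyl-2,3-dihydro-4H-pyran-4-one, via lithium enolate 14 (not isolated), via trifluoroacetyl diketone 15 (not isolated)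
Conditions: LiN(SiMe3)2 (1.1 equiv), THF, −78 °C; CF3CO2CH2CF3, −78 °C; 5% aq. HCl work-up; then 4-acetamidobenzenesulfonyl azide, Et3N, H2O (1 equiv), MeCN, rt
Reagents that add atoms: 4-acetamidobenzenesulfonyl azide, CC(=O)Nc1ccc(cc1)S(=O)(=O)N=[N+]=[N-]; 2,2,2-trifluoroethyl trifluoroacetate, O=C(OCC(F)(F)F)C(F)(F)F (in 15 only)
Why: Detrifluoroacetylative diazo transfer: the kinetic enolate 14 should form at the side-chain methylene, whose carbonyl is an ordinary conjugated ketone and not a vinylogous ester, C-trifluoroacetylation gives 15, and the sulfonyl azide then transfers N2 to the activated carbon with loss of the trifluoroacetyl group under Et3N, which is too weak a base to disturb C2.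

Step 8
Reactants: 17 acetylene
Product: 20 (triisopropylsiloxy)ethyne, via lithium acetylide 18 (not isolated), via lithium ethynolate 19 (not isolated)
Conditions: acetylene (excess), n-BuLi, THF, −78 °C; t-BuOOLi (from t-BuOOH and LiN(SiMe3)2, THF, −78 °C), −78 to −20 °C; TIPSOTf, −78 °C to rt; distillation
Reagents that add atoms: tert-butyl hydroperoxide, CC(C)(C)OO; triisopropylsilyl trifluoromethanesulfonate, CC(C)[Si](OS(=O)(=O)C(F)(F)F)(C(C)C)C(C)C
Why: Electrophilic oxygenation of a lithium acetylide by lithium tert-butyl peroxide gives the ynolate, which the bulky silyl triflate silylates on oxygen (the established one-flask route from terminal alkynes to 1-siloxyalkynes); excess acetylene and low temperature hold back disproportionation of 18.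

Step 9
Reactants: 16 (S)-6-(2-diazo-5-methylhex-4-enoyl)-2-phenyl-2,3-dihydro-4H-pyran-4-one; 20 (triisopropylsiloxy)ethyne
Product: 25 (S)-5-hydroxy-8-(3-methylbut-2-en-1-yl)-7-(triisopropylsiloxy)flavanone, via vinylketene 21 (not isolated), via cyclobutenone 22 (not isolated), via dienylketene 23 (not isolated), via cyclohexadienone 24 (not isolated)
Conditions: 20 (2 equiv), hν (420–450 nm LED), toluene (0.05 M), argon, rt; then 90 °C, dark
Reagents that add atoms: none
Why: Proposed new method: photochemical Wolff rearrangement of 16 (1,2-shift of the pyranonyl group with loss of N2) should give vinylketene 21, which adds the electron-rich alkyne 20 by [2+2] to cyclobutenone 22; on heating, 22 opens by four-electron conrotatory electrocyclic cleavage to dienylketene 23, which closes ring A by thermal six-electron disrotatory electrocyclisation (bond C4a–C5) to dienone 24, and enolisation gives phenol 25; the closest known reaction type is the Danheiser benzannulation of aryl and alkenyl alpha-diazo ketones with siloxyalkynes, which has not been shown for a vinylketene whose alkene is the enol-ether double bond of a 4-pyranone. Regiochemistry is set in the [2+2]: the nucleophilic CH terminus of 20 attacks the ketene carbonyl carbon, so C5–C6 and C7–C8 form and 5-OH, 7-OSi and 8-prenyl are fixed in one orientation. Ring opening of 22 is reversible, so only the isomer of 23 with the pyranonyl group cis to the ketene arm is drained; the ring geometry places the C4 carbonyl trans to the ketene-bearing carbon, which excludes closure onto oxygen. No stereocentre is created: the transient centres of 22 and 24 vanish on aromatisation, and C2 is a spectator because no acid or base is present. The step needs the Wolff shift to win over a 1,2-hydrogen shift of the carbene and over photochemistry of the enone; long-wavelength light that excites only the diazo chromophore and the acyl-diazo conformer with carbonyl and diazo groups syn are relied on for this.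

Step 10
Reactants: 25 (S)-5-hydroxy-8-(3-methylbut-2-en-1-yl)-7-(triisopropylsiloxy)flavanone; 26 1-bromo-3-methylbut-2-ene (prenyl bromide)
Product: 28 (2S)-5-hydroxy-8-(3-methylbut-2-en-1-yl)-7-[(3-methylbut-2-en-1-yl)oxy]-2-phenyl-2,3-dihydro-4H-chromen-4-one, via cesium phenoxide 27 (not isolated)
Conditions: CsF (1.5 equiv), 26 (1.2 equiv), DMF, 0 °C to rt
Reagents that add atoms: none
Why: Fluoride cleaves the aryl silyl ether to the 7-phenoxide 27, which is alkylated on oxygen in the same flask (one-pot desilylative Williamson etherification); the 5-OH is held by its hydrogen bond to C4=O and is much less acidic and nucleophilic, and no base stronger than a phenoxide is present, so C3 is not enolised and C2 stays (S).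

## Compound list

1 | (S)-3-hydroxy-3-phenylpropanoic acid | O[C@H](c1ccccc1)CC(=O)O | starting material
2 | benzotriazol-1-yl (S)-3-hydroxy-3-phenylpropanoate | O[C@H](c1ccccc1)CC(=O)On1nnc2ccccc12 | intermediate
3 | (S)-3-hydroxy-N-methoxy-N-methyl-3-phenylpropanamide | O[C@H](c1ccccc1)CC(=O)N(C)OC | intermediate
4 | 5-methylhex-4-enal | CC(C)=CCCC=O | starting material
5 | ethynylmagnesium bromide | C#C[Mg]Br | starting material
6 | (±)-7-methyloct-6-en-1-yn-3-ol | C#CC(O)CCC=C(C)C | intermediate
7 | (±)-triethyl[(7-methyloct-6-en-1-yn-3-yl)oxy]silane | C#CC(O[Si](CC)(CC)CC)CCC=C(C)C | intermediate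
8 | (±)-[7-methyl-3-(triethylsilyloxy)oct-6-en-1-yn-1-yl]lithium | [Li]C#CC(O[Si](CC)(CC)CC)CCC=C(C)C | intermediate
9 | lithium (1S)-3-[methoxy(methyl)amino]-3-oxo-1-phenylpropan-1-olate | [Li]O[C@H](c1ccccc1)CC(=O)N(C)OC | intermediate
10 | (1S)-1-hydroxy-10-methyl-1-phenyl-6-(triethylsilyloxy)undec-9-en-4-yn-3-one (C6 epimers) | O[C@H](c1ccccc1)CC(=O)C#CC(O[Si](CC)(CC)CC)CCC=C(C)C | intermediate
11 | (2S)-6-[5-methyl-1-(triethylsilyloxy)hex-4-en-1-yl]-2-phenyl-2,3-dihydro-4H-pyran-4-one (side-chain epimers) | O=C1C=C(C(O[Si](CC)(CC)CC)CCC=C(C)C)O[C@H](c2ccccc2)C1 | intermediate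
12 | (2S)-6-(1-hydroxy-5-methylhex-4-en-1-yl)-2-phenyl-2,3-dihydro-4H-pyran-4-one (side-chain epimers) | O=C1C=C(C(O)CCC=C(C)C)O[C@H](c2ccccc2)C1 | intermediate
13 | (S)-6-(5-methylhex-4-enoyl)-2-phenyl-2,3-dihydro-4H-pyran-4-one | O=C1C=C(C(=O)CCC=C(C)C)O[C@H](c2ccccc2)C1 | intermediate
14 | lithium 5-methyl-1-[(2S)-4-oxo-2-phenyl-3,4-dihydro-2H-pyran-6-yl]hexa-1,4-dien-1-olate | O=C1C=C(C(O[Li])=CCC=C(C)C)O[C@H](c2ccccc2)C1 | intermediate
15 | (2S)-6-[5-methyl-2-(trifluoroacetyl)hex-4-enoyl]-2-phenyl-2,3-dihydro-4H-pyran-4-one (side-chain epimers, enolised) | O=C1C=C(C(=O)C(CC=C(C)C)C(=O)C(F)(F)F)O[C@H](c2ccccc2)C1 | intermediate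
16 | (S)-6-(2-diazo-5-methylhex-4-enoyl)-2-phenyl-2,3-dihydro-4H-pyran-4-one | O=C1C=C(C(=O)C(=[N+]=[N-])CC=C(C)C)O[C@H](c2ccccc2)C1 | intermediate
17 | acetylene | C#C | starting material
18 | lithium acetylide | [Li]C#C | intermediate
19 | lithium ethynolate | [Li]OC#C | intermediate
20 | (triisopropylsiloxy)ethyne | C#CO[Si](C(C)C)(C(C)C)C(C)C | intermediate
21 | 5-methyl-2-[(2S)-4-oxo-2-phenyl-3,4-dihydro-2H-pyran-6-yl]hexa-1,4-dien-1-one | O=C1C=C(C(=C=O)CC=C(C)C)O[C@H](c2ccccc2)C1 | intermediate
22 | (2S)-6-[1-(3-methylbut-2-en-1-yl)-4-oxo-2-(triisopropylsilyloxy)cyclobut-2-en-1-yl]-2-phenyl-2,3-dihydro-4H-pyran-4-one (epimers at the ring carbon) | O=C1C=C(C2(CC=C(C)C)C(O[Si](C(C)C)(C(C)C)C(C)C)=CC2=O)O[C@H](c2ccccc2)C1 | intermediate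
23 | (3E)-7-methyl-4-[(2S)-4-oxo-2-phenyl-3,4-dihydro-2H-pyran-6-yl]-3-(triisopropylsilyloxy)octa-1,3,6-trien-1-one | O=C1C=C(/C(CC=C(C)C)=C(\C=C=O)O[Si](C(C)C)(C(C)C)C(C)C)O[C@H](c2ccccc2)C1 | intermediate
24 | (2S)-8-(3-methylbut-2-en-1-yl)-2-phenyl-7-(triisopropylsilyloxy)-2,3-dihydro-4H-chromene-4,5(4aH)-dione (C4a epimers) | O=C1C=C(O[Si](C(C)C)(C(C)C)C(C)C)C(CC=C(C)C)=C2O[C@H](c3ccccc3)CC(=O)C12 | intermediate
25 | (S)-5-hydroxy-8-(3-methylbut-2-en-1-yl)-7-(triisopropylsiloxy)flavanone | CC(C)=CCc1c(O[Si](C(C)C)(C(C)C)C(C)C)cc(O)c2c1O[C@H](c1ccccc1)CC2=O | intermediate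
26 | 1-bromo-3-methylbut-2-ene (prenyl bromide) | CC(C)=CCBr | starting material
27 | cesium (2S)-5-hydroxy-8-(3-methylbut-2-en-1-yl)-4-oxo-2-phenyl-3,4-dihydro-2H-chromen-7-olate | CC(C)=CCc1c([O-])cc(O)c2c1O[C@H](c1ccccc1)CC2=O.[Cs+] | intermediate
28 | (2S)-5-hydroxy-8-(3-methylbut-2-en-1-yl)-7-[(3-methylbut-2-en-1-yl)oxy]-2-phenyl-2,3-dihydro-4H-chromen-4-one | CC(C)=CCOc1cc(O)c2c(c1CC=C(C)C)O[C@H](c1ccccc1)CC2=O | target

## Step count and least certain steps

Total step count: 10. Longest linear sequence: 8 steps (steps 2, 3, 4, 5, 6, 7, 9, 10, from 4 and 5).

Step 9 (key step, Proposed new method).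
- Most likely to go wrong: the photogenerated carbene may be lost to a 1,2-hydrogen shift from the neighbouring CH2 of the prenyl chain, or the enone chromophore of the pyranone may react on its own, before the Wolff shift delivers 21. The alpha substituent on the diazo carbon and the cross-conjugated enedione make both exits easier than in simple aryl diazo ketones. Slow opening of 22 would also force prolonged heating, during which 20 can suffer oxygen-to-carbon silyl migration.
- Fallback (known chemistry; ring A taken from a preformed phloroglucinol and C2 set by catalysis): setting out from 26, commercial 5,7-dihydroxy-4H-chromen-4-one F1 is alkylated on both oxygens (K2CO3, DMF, 60 °C) to 5,7-bis(prenyloxy)chromone F2. Eu(fod)3 in CHCl3 at 60 °C should move the chelated 5-O-prenyl group to C8 by a para-Claisen–Cope sequence and give 5-hydroxy-7-(prenyloxy)-8-prenylchromone F3. Asymmetric 1,4-addition of phenylboronic acid to F3 ([Rh(OH)(cod)]2, chiral biaryl bisphosphine of the hand that leads to 2S, toluene–water) comes back to the route at 28.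

Step 7.
- Most likely to go wrong: deprotonation at C3 of the ring competing with enolisation of the side chain. That would lead to trifluoroacetylation at the wrong carbon or to beta-elimination of O1 with ring opening and loss of the C2 configuration, because both methylenes flank carbonyls of similar acidity.
- Fallback (C4 carbonyl masked so that one enolisable site remains): setting out from 11, isolated by leaving out the methanolysis of step 5, Luche reduction (NaBH4, CeCl3·7H2O, MeOH, −78 °C) gives the cis allylic alcohol (2S,4S)-6-[5-methyl-1-(triethylsilyloxy)hex-4-en-1-yl]-2-phenyl-3,4-dihydro-2H-pyran-4-ol F4. TBSCl and imidazole give the tert-butyldimethylsilyl ether F5. Pyridine-buffered HF·pyridine removes only the triethylsilyl group to give the side-chain alcohol F6, and buffered Dess–Martin oxidation gives the side-chain ketone F7. The trifluoroacetylation and diazo transfer of step 7, now without a competing site, lead through the trifluoroacetyl derivative F8 to the silyl-protected diazo ketone F9. TBAF buffered with AcOH frees the diazo allylic alcohol F10, and MnO2 in CH2Cl2 oxidises it to the enone, which comes back to the route at 16.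

Step 8.
- Most likely to go wrong: disproportionation of 18 to insoluble dilithium acetylide before oxygen transfer, and silylation of 19 on carbon instead of oxygen, since the unsubstituted ynolate carbon is less shielded than in the usual substituted cases.
- Fallback (ynolate by ring fragmentation instead of acetylide oxidation): the route is left at 17, which is replaced by commercial 3-phenylisoxazole F11. Lithiation at C5 (n-BuLi, THF, −78 °C) gives 5-lithio-3-phenylisoxazole F12, which should fragment on warming to benzonitrile and the same ynolate. The sequence comes back to the route at 19 and is silylated to 20 as in step 8.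

Step 10.
- Most likely to go wrong: alkylation of the ambident phenoxide at C6 or further alkylation at O5, and partial ring opening to the chalcone with erosion of the C2 configuration, because fluoride in DMF is appreciably basic.
- Fallback (deprotection and etherification separated, no base in the alkylation): setting out from 25, TBAF buffered with AcOH (THF, 0 °C) gives (S)-5,7-dihydroxy-8-prenylflavanone F13. Mitsunobu etherification of its more acidic 7-OH with 3-methylbut-2-en-1-ol (PPh3, DIAD, THF, 0 °C) comes back to the route at 28.

## Further compounds

F1 | step 9 | 5,7-dihydroxy-4H-chromen-4-one | O=c1ccoc2cc(O)cc(O)c12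
F2 | step 9 | 5,7-bis[(3-methylbut-2-en-1-yl)oxy]-4H-chromen-4-one | O=c1ccoc2cc(OCC=C(C)C)cc(OCC=C(C)C)c12
F3 | step 9 | 5-hydroxy-8-(3-methylbut-2-en-1-yl)-7-[(3-methylbut-2-en-1-yl)oxy]-4H-chromen-4-one | O=c1ccoc2c(CC=C(C)C)c(OCC=C(C)C)cc(O)c12
F4 | step 7 | (2S,4S)-6-[5-methyl-1-(triethylsilyloxy)hex-4-en-1-yl]-2-phenyl-3,4-dihydro-2H-pyran-4-ol | O[C@@H]1C=C(C(O[Si](CC)(CC)CC)CCC=C(C)C)O[C@H](c2ccccc2)C1
F5 | step 7 | tert-butyldimethyl{[(2S,4S)-6-[5-methyl-1-(triethylsilyloxy)hex-4-en-1-yl]-2-phenyl-3,4-dihydro-2H-pyran-4-yl]oxy}silane | CC(C)(C)[Si](C)(C)O[C@@H]1C=C(C(O[Si](CC)(CC)CC)CCC=C(C)C)O[C@H](c2ccccc2)C1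
F6 | step 7 | 1-[(2S,4S)-4-(tert-butyldimethylsilyloxy)-2-phenyl-3,4-dihydro-2H-pyran-6-yl]-5-methylhex-4-en-1-ol | CC(C)(C)[Si](C)(C)O[C@@H]1C=C(C(O)CCC=C(C)C)O[C@H](c2ccccc2)C1
F7 | step 7 | 1-[(2S,4S)-4-(tert-butyldimethylsilyloxy)-2-phenyl-3,4-dihydro-2H-pyran-6-yl]-5-methylhex-4-en-1-one | CC(C)(C)[Si](C)(C)O[C@@H]1C=C(C(=O)CCC=C(C)C)O[C@H](c2ccccc2)C1
F8 | step 7 | 1-[(2S,4S)-4-(tert-butyldimethylsilyloxy)-2-phenyl-3,4-dihydro-2H-pyran-6-yl]-5-methyl-2-(trifluoroacetyl)hex-4-en-1-one | CC(C)(C)[Si](C)(C)O[C@@H]1C=C(C(=O)C(CC=C(C)C)C(=O)C(F)(F)F)O[C@H](c2ccccc2)C1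
F9 | step 7 | 1-[(2S,4S)-4-(tert-butyldimethylsilyloxy)-2-phenyl-3,4-dihydro-2H-pyran-6-yl]-2-diazo-5-methylhex-4-en-1-one | CC(C)(C)[Si](C)(C)O[C@@H]1C=C(C(=O)C(=[N+]=[N-])CC=C(C)C)O[C@H](c2ccccc2)C1
F10 | step 7 | 2-diazo-1-[(2S,4S)-4-hydroxy-2-phenyl-3,4-dihydro-2H-pyran-6-yl]-5-methylhex-4-en-1-one | O[C@@H]1C=C(C(=O)C(=[N+]=[N-])CC=C(C)C)O[C@H](c2ccccc2)C1
F11 | step 8 | 3-phenylisoxazole | c1ccc(-c2ccon2)cc1
F12 | step 8 | 5-lithio-3-phenylisoxazole | [Li]c1cc(-c2ccccc2)no1
F13 | step 10 | (S)-5,7-dihydroxy-8-(3-methylbut-2-en-1-yl)flavanone | CC(C)=CCc1c(O)cc(O)c2c1O[C@H](c1ccccc1)CC2=O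
A1 | alternative 1 | 3,5-bis(benzyloxy)-2-(hydroxymethyl)phenol | OCc1c(O)cc(OCc2ccccc2)cc1OCc1ccccc1
A2 | alternative 1 | 3,5-bis(benzyloxy)-6-methylidenecyclohexa-2,4-dien-1-one | C=C1C(=O)C=C(OCc2ccccc2)C=C1OCc1ccccc1
A3 | alternative 1 | styrene | C=Cc1ccccc1
A4 | alternative 1 | (S)-5,7-bis(benzyloxy)flavan | c1ccc(COc2cc(OCc3ccccc3)c3c(c2)O[C@H](c2ccccc2)CC3)cc1
A5 | alternative 2 | (1S)-3-{2-bromo-4,6-bis[(3-methylbut-2-en-1-yl)oxy]phenyl}-3-(tert-butyldimethylsilyloxy)-1-phenylpropan-1-ol (either C3 epimer) | CC(C)=CCOc1cc(Br)c(C(C[C@H](O)c2ccccc2)O[Si](C)(C)C(C)(C)C)c(OCC=C(C)C)c1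
A6 | alternative 2 | (2S)-4-(tert-butyldimethylsilyloxy)-5,7-bis[(3-methylbut-2-en-1-yl)oxy]flavan (either C4 epimer) | CC(C)=CCOc1cc(OCC=C(C)C)c2c(c1)O[C@H](c1ccccc1)CC2O[Si](C)(C)C(C)(C)C
A7 | alternative 3 | (S)-4-phenyloxetan-2-one | O=C1C[C@@H](c2ccccc2)O1
A8 | alternative 3 | {2-fluoro-4,6-bis[(3-methylbut-2-en-1-yl)oxy]phenyl}lithium | [Li]c1c(F)cc(OCC=C(C)C)cc1OCC=C(C)C
A9 | alternative 3 | (S)-5,7-bis[(3-methylbut-2-en-1-yl)oxy]flavanone | CC(C)=CCOc1cc(OCC=C(C)C)c2c(c1)O[C@H](c1ccccc1)CC2=O
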